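The runs are calculated for an exercise, and the scatter is random.

Keep the books on the starting material, the limiting reagent of this flask, whose charge of 1.0 M stands against 1.30 M of partner. Three entries must add up to what was charged.

| flask | starting material | partner | remark | time |
|---|---|---|---|---|
| teal | 1 M | 0.65 M | run made earlier |  |
| amber | 1 M | 0.98 M | run made earlier |  |
| flask | 1.0 M | 1.30 M |  | 8.0 min |

| run | time / min | product / % | starting material / % |
|---|---|---|---|
| teal | 0.667 | 0 | 75 |
| teal | 2.00 | 3 | 50 |
| teal | 3.00 | 5 | 37 |
| teal | 5.00 | 18 | 21 |
| teal | 8.00 | 27 | 15 |
| teal | 10.0 | 32 | 10 |
| amber | 0.833 | 0 | 74 |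
| amber | 1.33 | 3 | 60 |
| amber | 2.00 | 4 | 50 |
| amber | 4.00 | 20 | 28 |
| amber | 6.00 | 28 | 18 |
| amber | 10.0 | 43 | 10 |

(readings scatter by 1.5 percentage points)

* product present at 8.0 min, in percent of the starting material charged
* starting material present at 8.0 min, in percent of the starting material charged
* dormant form present at 8.0 min, in percent of the starting material charged



The first entry is the starting material left. At 8.0 min the teal run reads 15%, and the amber run, taken midway between its readings at 6.00 min and 10.0 min, gives 14.0%. The two runs differ by 1 percentage point, so you book 14.0% for the flask.

The second entry is product, and here partner matters. Teal reads 27%, and amber, taken midway in the same way, gives 35.5%. Together they give 0.258 L mol⁻¹, the partner slope: the fraction of the charge gained as product at this time per molar of added partner. Carried from teal to the flask, it books 43.7%.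

The third entry is what no reading covers, 42.3%. Teal reads 5% of product at 3.00 min, when its starting material has fallen to 37%, so you book this entry as dormant form plus anything still on its way to product.

The forecast gave 45% of product, 11% of starting material and 44% of dormant form, and called this “an extrapolation”.

The flask gives 43.6% of product, 11.7% of starting material and 32.6% of dormant form.

    starting material ⇌ dormant form (K = 3.80, k = 0.00230 s⁻¹)
    starting material ⇌ open intermediate (K = 2.20, k = 0.00430 s⁻¹)
    partner → second intermediate (k = 0.00680 s⁻¹)
    open intermediate + second intermediate → product (k = 0.00630 L mol⁻¹ s⁻¹)

The flask's unread entry, 44.7%, is dormant form plus 12.1% of open intermediate. The partner slope booked 43.7% of product against the 43.6% of this flask, which stands there because of the time of the reading and the loss of starting material to dormant form, both ways, acting together: without that loss the flask reaches 55.4% at 8.0 min, and left until 80.0 min it reaches 87.5%. For the neighbour flask with 0.33 M of partner, the slope books 18.8% of product; that flask computes to 16.3%.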